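## Structural features

Lobophynin B is a cembranoid in which a 14-membered carbocycle (C1–C14) shares the C1–C2 bond with a 2,5-dihydrofuran (O, C2, C1, C15, C16). The tetrasubstituted C1=C15 alkene lies inside the small ring and is exocyclic to the large one. C15 carries the C17 acetoxymethyl group. The macrocycle holds two E trisubstituted alkenes (C3=C4, C11=C12) and a trans trisubstituted oxirane (C7–C8). There are three stereocentres: C7 and C8 (both R) are neighbours in the oxirane, and C2 (R) is five bonds away from them, so each element needs its own reagent control. The fragile sites are the doubly allylic C2–H ether (ionisation, oxidation, elimination toward a furan), the acid-sensitive oxirane and the allylic acetate. The real difficulties are the closure of the 14-membered ring in the presence of these groups, the tetrasubstituted alkene with three different oxygenated methylenes (C14, C16, C17) in a fixed arrangement, and placing one oxirane on one of three similar trisubstituted alkenes. The key step exploits the fact that C13–C14 is the only sp3–sp3 ring bond whose two carbons are both primary and allylic (C13 to C11=C12, C14 to C1=C15). The seco compound is therefore a bis(allylic bromide) whose C2–C13 part is a farnesane chain.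

## Logic of the disconnections

21 ⇒ 20 ⇒ 19. The acetyl C–O bond at the C17 oxygen is cut and the oxygen is carried as a silyl ether. An allylic acetate could ionise under nickel, a silyl ether cannot. The forward steps (fluoride, then acylation) must spare the oxirane and the doubly allylic ether, which mild conditions allow.

19 ⇒ 17. The C13–C14 bond is cut. This opens the only ring that is hard to close and gives an acyclic chain whose two ends are primary allylic bromides. The forward step must join the two primary termini head to head, keep E geometry at C11=C12 and run under high dilution. Compounds 17 and 19 were checked against 21: same configuration at C2, C7 and C8, same E alkenes, so no structural correction was needed.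

17 ⇒ 16 ⇒ 15. Both C–Br bonds go back to C–O, and both alcohols go back to one reduction of a methyl ester (C14) and a pivalate (C13). The two termini never need to be told apart. The demand is a neutral bromination, and 17 is used as soon as it is made.

15 ⇒ 14. The C1=C15 alkene is cut by ring-closing metathesis. The dihydrofuran becomes an acyclic ether of an acrylate and a 2-substituted allyl group. The forward step must close a tetrasubstituted alkene faster than the carbene can reach C3=C4.

14 ⇒ 10 + 13. The O–C16 bond is cut. The C15–C17 piece 13 already carries the silyl ether, so no halide at C17 ever enters the nickel step and no later oxygen exchange at C17 is needed. The forward step must alkylate a base-sensitive β-hydroxy acrylate without touching C2, hence silver oxide and no strong base.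

13 ⇒ 12 ⇒ 11. The C–Br and O–Si bonds go back to a symmetric diol. The only demand is monosilylation.

10 ⇒ 7 + 8 (through 9). The C1–C2 bond is cut by a Morita–Baylis–Hillman reaction, which sets C2. The oxirane is too far away to help, so the catalyst must control C2. A plain methyl acrylate gives no useful catalytic control, so the fluorinated acrylate 8 is used and the methyl ester is formed in the same flask.

7 ⇒ 6 ⇒ 5. The enal goes back to the allylic acetate. The acetate must be cleaved beside the pivalate.

5 ⇒ 4. The two C–O bonds of the oxirane are cut (Shi epoxidation), which removes two stereocentres. Site selectivity among three trisubstituted alkenes comes from the acyloxy groups that flank and deactivate the two outer alkenes. Face selectivity comes from the ketone catalyst.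

4 ⇒ 3 ⇒ 2 ⇒ 1. The C13–O bond is cut (allylic oxidation) and the acyl groups are removed. Commercial 1 already holds C2–C13, both E alkenes and the three methyl groups. The demand is E-selective oxidation of the terminal methyl group.

## Other disconnections considered

Alternative 1: The O–C2 bond is cut and the alkene is moved back to C1=C2. In the forward sense Cu(CF3COCHCOCF3)2 (divalent copper) would rearrange an open-chain substrate that has an oxirane on C15–C16 next to a C1=C2–C3=C4 diene. Oxygen would shift from C15 to C2 and give the dihydrofuran A1 with the C2 stereocentre.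
- In its favour: the tetrasubstituted C1=C15 alkene and the ring arise in one catalytic step without a ruthenium carbene. On that point it is better than step 11 of the chosen plan, because C3=C4 is part of the reacting system and cannot compete. The three oxygenated methylenes are differentiated from the start, which is equal to the chosen plan.
- Against it: C2 would depend on transfer of chirality from a quaternary oxirane carbon across a diene. A shift to C4 (a seven-membered ether) or ionisation to a pentadienyl cation would erode it. The substrate needs an enantiopure 2,2-disubstituted oxirane and a geometrically pure C1=C2 alkene, two extra stereochemical tasks. In A1 the C7=C8 bond is still an alkene, so the epoxidation would have to be done late on a tetraene that contains the electron-rich tetrasubstituted alkene. The chosen plan settles that on a farnesyl diester, where electronics decide.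
- Comparison: the macrocycle is still open in A1, so a C13–C14 closure like step 14 would follow anyway. The step count would be no lower.

Alternative 2: The O–C16 and C15–C17 bonds are cut. In the forward sense PdCl2(MeCN)2 (divalent palladium) with carbon monoxide, methanol and 1,4-benzoquinone would act on a 14-membered carbocycle that bears a free C2 hydroxyl and a C1=C15=C16 allene. Alkoxypalladation at C16, CO insertion at C15 and methanolysis would give the ester A2.
- In its favour: the ring and C17 are made in one step at the very end, and C17 never needs a protecting group. Reduction and acetylation of A2 are two steps, equal to the endgame of the chosen plan. No metathesis is needed for the tetrasubstituted alkene, which is better than the chosen plan.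
- Against it: the C2 carbinol would have to be set inside or before a macrocycle that carries an allene, most likely in a ring-closing carbonyl addition where control of C2 is hard. The chosen plan sets C2 on an open chain under catalyst control. Palladium dichloride, chloride and an oxidant are a risk for the trisubstituted oxirane. The hydride reduction of A2 must spare the oxirane.
- Comparison: the chosen plan spends more steps on protecting groups but keeps the order "stereocentres on the chain, ring last", which is the more reliable order.

Alternative 3: The C3–C4 bond is cut as an alkyne. In the forward sense Mo(≡C-C6H4-4-OMe)(OSiPh3)3 (hexavalent molybdenum) would close the cycloalkyne A3 from a diyne with loss of 2-butyne. Anti addition of hydrogen and methyl would then give the C3=C4 alkene.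
- In its favour: alkyne metathesis leaves alkenes and the oxirane alone and cannot scramble alkene geometry. On ring-closure reliability and on the safety of C11=C12 it is better than step 14. C2 and the oxirane are already in place.
- Against it: the tetrasubstituted alkene with three different groups would have to be made geometrically pure in an open chain, whereas the chosen plan lets the ring fix it. The anti hydromethylation must put the metal on C4, away from the C2 oxygen. The hydroxyl-directed ruthenium-catalysed trans-hydrostannation does the opposite, and a silyl ether at C2 gives no direction. After A3 there would still be hydrometalation, methylation, removal of two protecting groups, closure of the dihydrofuran at O–C16, desilylation and acetylation, against two steps after step 14.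
- Comparison: farnesol cannot supply the chain, since C3–C4 is the bond being made, so the route to the diyne would be longer.

Key step: step 14

Remark on numbering: cembrane numbering (C1–C17) is used for all compounds, so farnesol C1 is C2 and farnesol C12 is C13; the target is taken as (2R,7R,8R).

## Route

Step 1
Reactants: 1 (2E,6E)-farnesol
Product: 2 (2E,6E)-farnesyl acetate
Conditions: Ac2O, pyridine, DMAP (cat.), CH2Cl2, 0 °C → rt
Reagents that add atoms: acetic anhydride, CC(=O)OC(C)=O
Why: Acylation of a primary allylic alcohol; the acetate protects C2–OH and later deactivates the C3=C4 alkene toward the dioxirane.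

Step 2
Reactants: 2 (2E,6E)-farnesyl acetate
Product: 3 (2E,6E,10E)-12-hydroxyfarnesyl acetate (C13 alcohol)
Conditions: SeO2 (0.2 equiv), t-BuOOH (3 equiv), salicylic acid (0.1 equiv), CH2Cl2, 0 °C → rt, stopped short of full conversion
Reagents that add atoms: selenium dioxide, O=[Se]=O (oxygen carrier); tert-butyl hydroperoxide, CC(C)(C)OO (terminal oxidant)
Why: Catalytic selenium dioxide allylic oxidation (ene reaction, then [2,3]-sigmatropic shift) attacks the most electron-rich, least hindered alkene at the methyl group trans to the chain, which gives the E allylic alcohol; the allylic acetate shields C3=C4.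

Step 3
Reactants: 3 (2E,6E,10E)-12-hydroxyfarnesyl acetate
Product: 4 (2E,6E,10E)-12-(pivaloyloxy)farnesyl acetate
Conditions: PivCl, pyridine, DMAP (cat.), CH2Cl2, 0 °C
Reagents that add atoms: pivaloyl chloride, CC(C)(C)C(Cl)=O
Why: Acylation; the pivalate deactivates C11=C12 in step 4, survives the acetate cleavage of step 5 and is removed by the hydride of step 12 together with the ester reduction.

Step 4
Reactants: 4 (2E,6E,10E)-12-(pivaloyloxy)farnesyl acetate
Product: 5 (2E,6R,7R,10E)-6,7-epoxy-12-(pivaloyloxy)farnesyl acetate (7R,8R in cembrane numbering)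
Conditions: 1,2:4,5-di-O-isopropylidene-β-D-erythro-2,3-hexodiulo-2,6-pyranose (0.3 equiv), KHSO5 (as 2KHSO5·KHSO4·K2SO4), K2CO3, Bu4NHSO4, MeCN/CH2(OMe)2, aqueous Na2B4O7 buffer, 0 °C
Reagents that add atoms: potassium peroxymonosulfate, [K+].[O-]S(=O)(=O)OO
Why: Shi asymmetric epoxidation; the chiral dioxirane reacts through a spiro transition state with the central alkene, the only one not deactivated by an allylic acyloxy group, and the D-fructose-derived ketone delivers oxygen to the face of an E trisubstituted alkene that gives the (R,R)-oxirane.

Step 5
Reactants: 5 (2E,6R,7R,10E)-6,7-epoxy-12-(pivaloyloxy)farnesyl acetate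
Product: 6 (2E,6R,7R,10E)-6,7-epoxy-12-(pivaloyloxy)farnesol
Conditions: K2CO3 (0.3 equiv), MeOH, 0 °C
Reagents that add atoms: none
Why: Base-catalysed transesterification removes the unhindered acetate far faster than the pivalate; the oxirane is stable to methanolic carbonate at 0 °C.

Step 6
Reactants: 6 (2E,6R,7R,10E)-6,7-epoxy-12-(pivaloyloxy)farnesol
Product: 7 (2E,6R,7R,10E)-6,7-epoxy-12-(pivaloyloxy)farnesal
Conditions: MnO2 (activated, excess), CH2Cl2, rt
Reagents that add atoms: none
Why: Chemoselective oxidation of a primary allylic alcohol to the enal under neutral conditions, which keeps the E geometry and the oxirane.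

Step 7
Reactants: 7 (2E,6R,7R,10E)-6,7-epoxy-12-(pivaloyloxy)farnesal; 8 1,1,1,3,3,3-hexafluoropropan-2-yl acrylate
Product: 10 methyl 2-[(1R,2E,6R,7R,10E)-6,7-epoxy-1-hydroxy-3,7,11-trimethyl-12-(pivaloyloxy)dodeca-2,10-dien-1-yl]acrylate, via hexafluoroisopropyl ester 9 (not isolated)
Conditions: β-isocupreidine (0.1 equiv), DMF, −55 °C; then MeOH, Et3N, −20 °C → rt
Reagents that add atoms: methanol, CO
Why: Catalytic asymmetric Morita–Baylis–Hillman reaction; the quinuclidine nitrogen adds to the activated acrylate, the ammonium enolate attacks the aldehyde, and the phenolic OH of the catalyst hydrogen-bonds to the alkoxide so that only the betaine leading to the (R)-carbinol eliminates quickly, which sets C2. The active ester is then exchanged for the methyl ester in the same flask.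

Step 8
Reactants: 11 2-methylidenepropane-1,3-diol
Product: 12 2-{[(tert-butyldimethylsilyl)oxy]methyl}prop-2-en-1-ol
Conditions: NaH (1.0 equiv), THF, 0 °C; TBSCl (1.0 equiv)
Reagents that add atoms: tert-butyldimethylsilyl chloride, CC(C)(C)[Si](C)(C)Cl
Why: Monosilylation of a symmetric diol through its sparingly soluble monosodium alkoxide, which reacts once.

Step 9
Reactants: 12 2-{[(tert-butyldimethylsilyl)oxy]methyl}prop-2-en-1-ol
Product: 13 {[2-(bromomethyl)prop-2-en-1-yl]oxy}(tert-butyl)dimethylsilane
Conditions: CBr4, PPh3, CH2Cl2, 0 °C
Reagents that add atoms: tetrabromomethane, BrC(Br)(Br)Br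
Why: Appel bromination of a primary allylic alcohol under neutral conditions that leave the silyl ether in place.

Step 10
Reactants: 10 methyl ester of the (R)-Morita–Baylis–Hillman adduct; 13 {[2-(bromomethyl)prop-2-en-1-yl]oxy}(tert-butyl)dimethylsilane
Product: 14 methyl 2-[(1R,2E,6R,7R,10E)-1-({2-[(tert-butyldimethylsilyloxy)methyl]prop-2-en-1-yl}oxy)-6,7-epoxy-3,7,11-trimethyl-12-(pivaloyloxy)dodeca-2,10-dien-1-yl]acrylate
Conditions: Ag2O (2 equiv), 13 (3 equiv), Bu4NI (cat.), CH2Cl2, rt → 40 °C, dark
Reagents that add atoms: none
Why: Silver oxide-mediated O-alkylation with a reactive allylic bromide; no free alkoxide is formed, so the β-hydroxy acrylate is protected from oxa-Michael addition and elimination, and the C2–O bond is not broken, so C2 is retained.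

Step 11
Reactants: 14 diene ether
Product: 15 methyl (2R)-4-[(tert-butyldimethylsilyloxy)methyl]-2-[(1E,5R,6R,9E)-5,6-epoxy-2,6,10-trimethyl-11-(pivaloyloxy)undeca-1,9-dien-1-yl]-2,5-dihydrofuran-3-carboxylate
Conditions: RuCl2(=CH-C6H4-2-OiPr)(C17H18N2) [C17H18N2 = 1,3-bis(2-methylphenyl)imidazolidin-2-ylidene] (10 mol %), toluene, 70 °C, argon purge
Reagents that add atoms: none
Why: Ring-closing metathesis of two 1,1-disubstituted alkenes to a tetrasubstituted 2,5-dihydrofuran; the small N-aryl groups of the carbene ligand leave room for the crowded ruthenacyclobutane. Closure onto C1 keeps one unsubstituted carbon next to ruthenium, whereas the competing five-membered closure onto C3=C4 would place two fully substituted carbons there. C2 is not touched.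

Step 12
Reactants: 15 dihydrofuran ester
Product: 16 {(2R)-4-[(tert-butyldimethylsilyloxy)methyl]-2-[(1E,5R,6R,9E)-5,6-epoxy-11-hydroxy-2,6,10-trimethylundeca-1,9-dien-1-yl]-2,5-dihydrofuran-3-yl}methanol (C13,C14 diol)
Conditions: iBu2AlH (6 equiv), CH2Cl2, −78 °C; aqueous KNaC4H4O6 work-up
Reagents that add atoms: none
Why: 1,2-Reduction of the conjugated ester and reductive cleavage of the pivalate in one operation; at −78 °C the trisubstituted oxirane and the silyl ether are not attacked.

Step 13
Reactants: 16 C13,C14 diol
Product: 17 C13,C14-seco bis(allylic bromide) with C17 as TBS ether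
Conditions: CBr4, PPh3, 2,6-lutidine, CH2Cl2, −30 → 0 °C; used at once
Reagents that add atoms: tetrabromomethane, BrC(Br)(Br)Br
Why: Twofold Appel bromination of two primary allylic alcohols with direct displacement at the primary carbons; the buffered, neutral medium spares the oxirane and the silyl ether.

Step 14
Reactants: 17 C13,C14-seco bis(allylic bromide)
Product: 19 lobophynin B skeleton with a C17 TBS ether, via allylnickel bromide 18 (not isolated)
Conditions: Ni(CO)4 (zerovalent nickel, 6 equiv), N-methyl-2-pyrrolidone, 50 °C, argon, closed and scrubbed system; 17 added by syringe pump over 12 h to a final 0.003 M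
Reagents that add atoms: none
Why: Oxidative addition of zerovalent nickel to the less hindered C13–Br bond gives allylnickel bromide 18, which takes up the C14 allylic bromide of the same molecule; carbon–carbon bond formation at the two primary termini and loss of NiBr2 give the 1,5-diene. The closest known reaction type is the tetracarbonylnickel-mediated intramolecular coupling of α,ω-bis(allylic bromides) to macrocyclic 1,5-dienes in polar aprotic solvents. The 14-membered carbocycle is closed by head-to-head union of two sp3 carbons, and slow addition keeps the allyl transfer intramolecular. No stereocentre is formed, and C2, C7 and C8 are not next to a reacting centre. The step needs regioselectivity for C13 and C14 over C11 and C15: C11 is secondary and would lead to a twelve-membered ring, and C15 is fully substituted and held in the dihydrofuran. The step also needs E geometry at C11=C12 to survive; the allyl unit is formed from 17 in the arrangement that corresponds to the E alkene, and the moderate temperature limits its equilibration. Both termini start as electrophiles, so no carbanion arises next to the oxirane or the allylic ethers, and the C17 silyl ether offers nickel no leaving group.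

Step 15
Reactants: 19 macrocyclic C17 TBS ether
Product: 20 macrocyclic C17 alcohol (deacetyl-lobophynin B)
Conditions: Bu4NF, THF, 0 °C
Reagents that add atoms: none
Why: Fluoride-induced cleavage of a primary silyl ether; the oxirane, the alkenes and the cyclic allylic ether are inert to fluoride at 0 °C.

Step 16
Reactants: 20 macrocyclic C17 alcohol
Product: 21 lobophynin B
Conditions: Ac2O, pyridine, DMAP (cat.), CH2Cl2, 0 °C → rt
Reagents that add atoms: acetic anhydride, CC(=O)OC(C)=O
Why: Acetylation of a primary allylic alcohol under mild basic conditions that do not ionise the doubly allylic C2–O bond or open the oxirane.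

## Compound list

1 | (2E,6E)-farnesol | CC(C)=CCC/C(C)=C/CC/C(C)=C/CO | starting material
2 | (2E,6E)-farnesyl acetate | CC(C)=CCC/C(C)=C/CC/C(C)=C/COC(C)=O | intermediate
3 | (2E,6E,10E)-12-hydroxyfarnesyl acetate | OC/C(C)=C/CC/C(C)=C/CC/C(C)=C/COC(C)=O | intermediate
4 | (2E,6E,10E)-12-(pivaloyloxy)farnesyl acetate | CC(C)(C)C(=O)OC/C(C)=C/CC/C(C)=C/CC/C(C)=C/COC(C)=O | intermediate
5 | (2E,6R,7R,10E)-6,7-epoxy-12-(pivaloyloxy)farnesyl acetate | CC(C)(C)C(=O)OC/C(C)=C/CC[C@@]1(C)O[C@@H]1CC/C(C)=C/COC(C)=O | intermediate
6 | (2E,6R,7R,10E)-6,7-epoxy-12-(pivaloyloxy)farnesol | CC(C)(C)C(=O)OC/C(C)=C/CC[C@@]1(C)O[C@@H]1CC/C(C)=C/CO | intermediate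
7 | (2E,6R,7R,10E)-6,7-epoxy-12-(pivaloyloxy)farnesal | CC(C)(C)C(=O)OC/C(C)=C/CC[C@@]1(C)O[C@@H]1CC/C(C)=C/C=O | intermediate
8 | 1,1,1,3,3,3-hexafluoropropan-2-yl acrylate | C=CC(=O)OC(C(F)(F)F)C(F)(F)F | starting material
9 | hexafluoroisopropyl ester of the (R)-Morita–Baylis–Hillman adduct of 7 (not isolated) | CC(C)(C)C(=O)OC/C(C)=C/CC[C@@]1(C)O[C@@H]1CC/C(C)=C/[C@@H](O)C(=C)C(=O)OC(C(F)(F)F)C(F)(F)F | intermediate
10 | methyl 2-[(1R,2E,6R,7R,10E)-6,7-epoxy-1-hydroxy-3,7,11-trimethyl-12-(pivaloyloxy)dodeca-2,10-dien-1-yl]acrylate | CC(C)(C)C(=O)OC/C(C)=C/CC[C@@]1(C)O[C@@H]1CC/C(C)=C/[C@@H](O)C(=C)C(=O)OC | intermediate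
11 | 2-methylidenepropane-1,3-diol | C=C(CO)CO | starting material
12 | 2-{[(tert-butyldimethylsilyl)oxy]methyl}prop-2-en-1-ol | C=C(CO)CO[Si](C)(C)C(C)(C)C | intermediate
13 | {[2-(bromomethyl)prop-2-en-1-yl]oxy}(tert-butyl)dimethylsilane | C=C(CBr)CO[Si](C)(C)C(C)(C)C | intermediate
14 | C2 O-{2-[(tert-butyldimethylsilyloxy)methyl]allyl} ether of 10 | CC(C)(C)C(=O)OC/C(C)=C/CC[C@@]1(C)O[C@@H]1CC/C(C)=C/[C@@H](OCC(=C)CO[Si](C)(C)C(C)(C)C)C(=C)C(=O)OC | intermediate
15 | methyl (2R)-4-[(tert-butyldimethylsilyloxy)methyl]-2-[(1E,5R,6R,9E)-5,6-epoxy-2,6,10-trimethyl-11-(pivaloyloxy)undeca-1,9-dien-1-yl]-2,5-dihydrofuran-3-carboxylate | CC(C)(C)C(=O)OC/C(C)=C/CC[C@@]1(C)O[C@@H]1CC/C(C)=C/[C@H]2OCC(CO[Si](C)(C)C(C)(C)C)=C2C(=O)OC | intermediate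
16 | C13,C14 diol: {(2R)-4-[(tert-butyldimethylsilyloxy)methyl]-2-[(1E,5R,6R,9E)-5,6-epoxy-11-hydroxy-2,6,10-trimethylundeca-1,9-dien-1-yl]-2,5-dihydrofuran-3-yl}methanol | OC/C(C)=C/CC[C@@]1(C)O[C@@H]1CC/C(C)=C/[C@H]2OCC(CO[Si](C)(C)C(C)(C)C)=C2CO | intermediate
17 | C13,C14-seco bis(allylic bromide), C17 TBS ether | BrC/C(C)=C/CC[C@@]1(C)O[C@@H]1CC/C(C)=C/[C@H]2OCC(CO[Si](C)(C)C(C)(C)C)=C2CBr | intermediate
18 | C13 allylnickel bromide of 17 (divalent nickel, drawn as the σ-allyl form; not isolated) | Br[Ni]C/C(C)=C/CC[C@@]1(C)O[C@@H]1CC/C(C)=C/[C@H]2OCC(CO[Si](C)(C)C(C)(C)C)=C2CBr | intermediate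
19 | lobophynin B skeleton with C17 TBS ether | CC(C)(C)[Si](C)(C)OCC1=C2CC/C(C)=C/CC[C@@]3(C)O[C@@H]3CC/C(C)=C/[C@H]2OC1 | intermediate
20 | C17 alcohol (deacetyl-lobophynin B) | OCC1=C2CC/C(C)=C/CC[C@@]3(C)O[C@@H]3CC/C(C)=C/[C@H]2OC1 | intermediate
21 | lobophynin B | CC(=O)OCC1=C2CC/C(C)=C/CC[C@@]3(C)O[C@@H]3CC/C(C)=C/[C@H]2OC1 | target

## Step count and least certain steps

Total: 16 steps. Longest linear sequence: 14 steps (steps 1–7 and 10–16); steps 8 and 9 form a two-step side branch.

Step 14 (key step). The most likely failures are:
- loss of E geometry at C11=C12 by equilibration of the allylnickel unit;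
- coupling through the secondary C11 terminus;
- intermolecular coupling if the addition is too fast;
- opening of the oxirane by NiBr2 and bromide as they build up.

Fallback (same bond, reversed polarity at C13), from 15 back to 19: the allylic pivalate of 15 would be exchanged with PhSO2Na and Pd(PPh3)4 (zerovalent palladium) to give the C13 phenyl sulfone ester F1. Reduction with iBu2AlH gives the sulfone alcohol F2, and CBr4/PPh3 gives the sulfone bromide F3. KN(SiMe3)2 in THF at −78 °C under high dilution closes the ring by alkylation of the sulfonyl-stabilised C13 carbanion with the C14 bromide, giving the macrocyclic C13 sulfone F4. Buffered Na(Hg) in methanol removes the sulfonyl group and gives 19. The carbanion sits at C13, away from the oxirane and from the oxygens of the dihydrofuran.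

Step 7. The most likely failure is slow addition of the ammonium enolate to a β,β-disubstituted enal at low temperature, so that conversion stalls or control over C2 erodes.

Fallback (aldol, then methylenation), from 7 back to 10: addition of the dilithium enolate of (S)-2-hydroxy-1,2,2-triphenylethyl acetate (LiN(iPr)2, THF, −78 °C) to 7 gives the auxiliary-bound β-hydroxy ester F5. K2CO3 in methanol gives the methyl (S)-β-hydroxy ester F6. Double deprotonation (LiN(iPr)2, 2.2 equiv) and reaction with dimethyl(methylidene)ammonium iodide, in the manner of a Fráter–Seebach alkylation, gives the α-(dimethylaminomethyl) ester F7. Quaternisation with MeI and elimination with DBU give 10.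

Step 11. The most likely failure is slow closure of the tetrasubstituted alkene, which gives the ruthenium carbene at C15 time to attack C3=C4 (loss of the chain) or to decompose.

Fallback (ester tether, then ring closure at O–C16 by alkylation), from 7 back to 15: step 7 is repeated, but the active ester 9 is quenched with 2-(chloromethyl)prop-2-en-1-ol in place of methanol. This gives the 2-(chloromethyl)allyl ester F8. Ring-closing metathesis with the same ruthenium catalyst joins C1 and C15 within a butenolide, giving the chloromethyl butenolide F9. In this substrate attack on C3=C4 would need a seven-membered ring. Ag2O then lets the C2 hydroxyl displace the allylic chloride, which is held cis to it, giving the bicyclic lactone F10. LiOH opens the lactone, TBSCl/imidazole silylates both oxygens, and K2CO3 in aqueous methanol frees the acid, giving the C17 silyloxy acid F11. MeI/K2CO3 in DMF gives 15.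

## Further compounds

F1 | step 14 | C13 phenyl sulfone ester | O=S(=O)(c1ccccc1)C/C(C)=C/CC[C@@]1(C)O[C@@H]1CC/C(C)=C/[C@H]2OCC(CO[Si](C)(C)C(C)(C)C)=C2C(=O)OC
F2 | step 14 | sulfone alcohol | O=S(=O)(c1ccccc1)C/C(C)=C/CC[C@@]1(C)O[C@@H]1CC/C(C)=C/[C@H]2OCC(CO[Si](C)(C)C(C)(C)C)=C2CO
F3 | step 14 | sulfone bromide | O=S(=O)(c1ccccc1)C/C(C)=C/CC[C@@]1(C)O[C@@H]1CC/C(C)=C/[C@H]2OCC(CO[Si](C)(C)C(C)(C)C)=C2CBr
F4 | step 14 | macrocyclic C13 sulfone (C13 configuration not defined) | CC(C)(C)[Si](C)(C)OCC1=C2CC(S(=O)(=O)c3ccccc3)/C(C)=C/CC[C@@]4(C)O[C@@H]4CC/C(C)=C/[C@H]2OC1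
F5 | step 7 | auxiliary-bound β-hydroxy ester | CC(C)(C)C(=O)OC/C(C)=C/CC[C@@]1(C)O[C@@H]1CC/C(C)=C/[C@@H](O)CC(=O)O[C@@H](c1ccccc1)C(O)(c1ccccc1)c1ccccc1
F6 | step 7 | methyl (S)-β-hydroxy ester | CC(C)(C)C(=O)OC/C(C)=C/CC[C@@]1(C)O[C@@H]1CC/C(C)=C/[C@@H](O)CC(=O)OC
F7 | step 7 | α-(dimethylaminomethyl) ester (C1 configuration not defined) | CC(C)(C)C(=O)OC/C(C)=C/CC[C@@]1(C)O[C@@H]1CC/C(C)=C/[C@@H](O)C(CN(C)C)C(=O)OC
F8 | step 11 | 2-(chloromethyl)allyl ester | CC(C)(C)C(=O)OC/C(C)=C/CC[C@@]1(C)O[C@@H]1CC/C(C)=C/[C@@H](O)C(=C)C(=O)OCC(=C)CCl
F9 | step 11 | chloromethyl butenolide | CC(C)(C)C(=O)OC/C(C)=C/CC[C@@]1(C)O[C@@H]1CC/C(C)=C/[C@@H](O)C2=C(CCl)COC2=O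
F10 | step 11 | bicyclic lactone | CC(C)(C)C(=O)OC/C(C)=C/CC[C@@]1(C)O[C@@H]1CC/C(C)=C/[C@H]2OCC3=C2C(=O)OC3
F11 | step 11 | C17 silyloxy acid | CC(C)(C)C(=O)OC/C(C)=C/CC[C@@]1(C)O[C@@H]1CC/C(C)=C/[C@H]2OCC(CO[Si](C)(C)C(C)(C)C)=C2C(=O)O
A1 | alternative 1 | open-chain 2,5-dihydrofuran with C2 set, C13 and C14 as TBS ethers, C17 as TBDPS ether | CC(C)(C)[Si](c1ccccc1)(c1ccccc1)OCC2=C(CO[Si](C)(C)C(C)(C)C)[C@@H](/C=C(\C)CC/C=C(\C)CC/C=C(\C)CO[Si](C)(C)C(C)(C)C)OC2
A2 | alternative 2 | lobophynin B skeleton with C17 as methyl ester | COC(=O)C1=C2CC/C(C)=C/CC[C@@]3(C)O[C@@H]3CC/C(C)=C/[C@H]2OC1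
A3 | alternative 3 | 14-membered cycloalkyne (C3≡C4) with oxirane, C11=C12 and tetrasubstituted alkene in place | CC[Si](CC)(CC)O[C@@H]1C#CCC[C@H]2O[C@]2(C)CC/C=C(\C)CC/C1=C(/COCc3ccc(OC)cc3)CO[Si](C)(C)C(C)(C)C
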